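**Amounts charged.** Count amounts as fractions of the starting material charged, and open one ledger for it with three entries: left, target, and an unseen entry for whatever neither reading shows.

common to all: free catalyst 0.18 mol%

| run | starting material | second substrate | partner | protic impurity | temperature | remark | time |
|---|---|---|---|---|---|---|---|
| epsilon | 10 mM | 0.50 equiv | 1.5 equiv | 5 mM | 75 °C | run made earlier |  |
| beta | 5 mM | 0.50 equiv | 1.5 equiv | 5 mM | 90 °C | run made earlier |  |
| gamma | 20 mM | 0.50 equiv | 1.5 equiv | 5 mM | 75 °C | run made earlier |  |
| delta | 10 mM | 0.50 equiv | 1.5 equiv | 10 mM | 90 °C | run made earlier |  |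
| violet | 10 mM | 0.500 equiv | 1.50 equiv (fed, over 4.0 min) | 5.00 mM | 90 °C | all else is in the flask from the start; the feed brings no volume worth counting | 40 min |
| green | 10 mM | 0.500 equiv | 1.50 equiv | 5.00 mM | 90 °C | everything together at the start | 40 min |
| red | 10 mM | 0.500 equiv (fed, over 15 min) | 1.50 equiv | 5.00 mM | 90 °C | all else is in the flask from the start; the feed brings no volume worth counting | 40 min |
| ochre | 10 mM | 0.500 equiv (fed, over 15 min) | 1.50 equiv | 5.00 mM |  | the addition at 50 °C, then warmed to 90 °C; the feed brings no volume worth counting | 40 min |

| run | time / min | target / % | starting material / % |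
|---|---|---|---|
| epsilon | 4.00 | 3.3 | 96.6 |
| epsilon | 8.00 | 7.0 | 91.4 |
| epsilon | 12.0 | 7.8 | 85.6 |
| epsilon | 25.0 | 10.7 | 74.4 |
| epsilon | 50.0 | 12.2 | 63.5 |
| beta | 8.00 | 6.6 | 87.8 |
| beta | 15.0 | 7.5 | 80.7 |
| beta | 25.0 | 6.6 | 74.7 |
| beta | 30.0 | 9.9 | 74.4 |
| beta | 40.0 | 8.9 | 69.5 |
| gamma | 15.0 | 11.9 | 70.7 |
| gamma | 30.0 | 14.0 | 57.4 |
| gamma | 50.0 | 13.5 | 49.7 |
| gamma | 60.0 | 13.5 | 48.9 |
| gamma | 80.0 | 14.6 | 48.4 |
| delta | 8.00 | 9.3 | 81.3 |
| delta | 15.0 | 8.3 | 73.7 |
| delta | 25.0 | 8.9 | 69.2 |
| delta | 30.0 | 9.4 | 67.0 |
| delta | 40.0 | 8.5 | 65.9 |

(readings scatter by 1 percentage point)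



1. the flask that comes out highest in amount of target, in percent of the starting material charged, or "all alike" when all lie within 1.5 percentage points (violet / green / red / ochre / all alike)
2. target at the end, in percent of the starting material charged, violet
3. target at the end, in percent of the starting material charged, green
4. target at the end, in percent of the starting material charged, red
5. target at the end, in percent of the starting material charged, ochre

**Both ends.** Read the start first: epsilon at 4.00 min shows a kept fraction of 0.971, rough within the scatter, so the unseen entry opens nearly empty. Then read the late end: in delta, between 8.00 min and 40.0 min, starting material falls from 81.3 % to 65.9 % while target goes from 9.3 % to 8.5 %, so the unseen entry takes more of the late loss than target does.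

**Kept share.** Join the ends with one number: beta at 40.0 min gives 0.292 for the kept share, which is target standing over the fraction of starting material lost, the selectivity to target. The last readings of the other runs give 0.334 in epsilon, 0.283 in gamma and 0.249 in delta, a narrow band across changes of charge, temperature and impurity.

**Closing books.** Take the kept share from beta, whose impurity matches the new flasks, and the lost fraction 34 percentage points from delta, whose starting material matches, which gives target near 9.95 %. Read the unseen entry as loss after target has formed, a judgement and no proof, since no earlier run was fed; on that judgement, assume that the kept share and the target entry hold under feeding, and commit to target in violet, green, red and ochre lying within 1.5 points, with no claim for the other entries.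

**The forecast.** The forecast differs on red, naming red at 16 % against 10.5 % for violet, 10 % for green and 11.5 % for ochre, “so red should be clearly best”.

**The result.** The flasks give 9.75 % for violet, 9.73 % for green, 9.51 % for red and 9.71 % for ochre, so the answer is all alike.

    partner + catalyst intermediate A → free catalyst + target (k = 47.0 M⁻¹ s⁻¹, Ea = 60.0 kJ mol⁻¹)
    second substrate + free catalyst ⇌ catalyst intermediate B (K = 120 M⁻¹, k = 530 M⁻¹ s⁻¹, Ea = 55.0 kJ mol⁻¹, ΔH = −14.0 kJ mol⁻¹)
    target ⇌ isomer of the product (K = 0.940, k = 6.60 × 10⁻⁴ s⁻¹, Ea = 110 kJ mol⁻¹, ΔH = 0 kJ mol⁻¹)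
    partner + protic impurity → quenched reagent (k = 0.150 M⁻¹ s⁻¹, Ea = 71.0 kJ mol⁻¹)
    starting material + free catalyst ⇌ catalyst intermediate A (K = 3400 M⁻¹, k = 62.0 M⁻¹ s⁻¹, Ea = 57.0 kJ mol⁻¹, ΔH = −33.0 kJ mol⁻¹)
    partner + catalyst intermediate B → free catalyst + second product (k = 320 M⁻¹ s⁻¹, Ea = 47.0 kJ mol⁻¹)
    partner + target → over-reaction product (k = 0.450 M⁻¹ s⁻¹, Ea = 73.0 kJ mol⁻¹)
    (constants at 90 °C)

**One reason.** Green ends with 56.0 % left, 9.73 % target, 27.2 % over-reaction product and 7.00 % isomer of the product, so its kept share is 0.221 on a lost fraction of 44 points, a lower share on a larger loss than the ledger entered. Remove the step of partner with target from green and target rises from 9.73 % to 32.8 %, the largest single effect among the removals. The neighbour of green charged with 3.80 equiv of partner loses 87 points of its starting material and keeps a share of 0.0321.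

The earlier runs and the new flask stem from a simulated flask from invented constants; scatter was added.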